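**Strategy**

Everything rests on cutting the seven-membered ring (C3a–C4–C5–C6–C7–C8–C8a, azulene numbering) at C4–C5 and C8–C8a. Its substitution pattern, isopropyl at C4 beside the oxygen at C5 and the methyl carbinol C7 in a 1,3-relation to C5, maps onto an isopropyl-substituted vinylcarbenoid (C8a, C3a, C4) and a prenal-derived 1-silyloxy-3-methylbutadiene (C5–C8). One rhodium-catalysed enantioselective cyclopropanation/divinylcyclopropane Cope sequence (formal (4+3)) closes this ring, sets the cis C4/C5 pair in absolute terms and leaves an enoate at C8a=C3a and an olefin at C6=C7. From these handles C3a/C8a (cyclopentene annulation), C7 and the C1–C2 epoxide are relayed by substrate control.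

Key step: step 4

Remark on locants: the azulene locants of the target (C1–C3, C3a, C4–C8, C8a) are used in the discussion of all compounds; β is the face of the C5 oxygen, and the target is (1S,2R,3aR,4S,5R,7R,8aS).
Remark on the catalyst: Rh2(R-DOSP)4 is assigned on the assumption that it attacks the same carbenoid face as in its cyclopropanations of styrene; should the sense prove opposite, Rh2(S-DOSP)4 is used instead.

**Route**

Step 1
Reactants: 1 3-methylbutanal; 2 ethyl diazoacetate
Product: 3 ethyl 2-diazo-3-hydroxy-5-methylhexanoate (racemic)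
Conditions: DBU (10 mol%), MeCN, rt
Reagents that add atoms: none
Why: Base-catalysed aldol-type addition of the diazoacetate carbon to the aldehyde is a standard entry to β-hydroxy-α-diazo esters; the racemic carbinol centre is destroyed in step 2.

Step 2
Reactants: 3 ethyl 2-diazo-3-hydroxy-5-methylhexanoate
Product: 4 ethyl (E)-2-diazo-5-methylhex-3-enoate
Conditions: POCl3, Et3N, CH2Cl2, 0 °C; used at once
Reagents that add atoms: none
Why: Dehydration of a β-hydroxy-α-diazo ester (ionisation of the dichlorophosphate assisted by the diazo carbon, then loss of a C4 proton) is the usual route to vinyldiazoacetates and should give the conjugated E-olefin for steric reasons.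

Step 3
Reactants: 5 3-methylbut-2-enal
Product: 6 (E)-tert-butyldimethyl[(3-methylbuta-1,3-dien-1-yl)oxy]silane
Conditions: TBSOTf, Et3N, Et2O, 0 °C to rt; distillation
Reagents that add atoms: tert-butyldimethylsilyl trifluoromethanesulfonate, CC(C)(C)[Si](C)(C)OS(=O)(=O)C(F)(F)F
Why: Silyl dienol ether formation by soft enolisation (O-silylation, then γ-deprotonation of a methyl group) of the enal; the preferred s-trans conformer should give the 1E geometry that step 4 needs.

Step 4
Reactants: 4 ethyl (E)-2-diazo-5-methylhex-3-enoate; 6 (E)-tert-butyldimethyl[(3-methylbuta-1,3-dien-1-yl)oxy]silane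
Product: 8 ethyl (3S,4S)-4-[(tert-butyldimethylsilyl)oxy]-6-methyl-3-(propan-2-yl)cyclohepta-1,5-diene-1-carboxylate, via cis-divinylcyclopropane 7 (not isolated)
Conditions: Rh2(R-DOSP)4 (1 mol%), 6 (3 equiv), pentane, slow addition of 4 at −78 °C, then rt to 40 °C
Reagents that add atoms: none
Why: Rh2(R-DOSP)4 converts 4 into a donor/acceptor vinylcarbenoid that cyclopropanates the 1,1-disubstituted C7=C8 bond of 6 (attack begins at the unhindered, most nucleophilic terminus C8, while the trans-1,2-disubstituted enol ether is sterically shielded), placing the dienyl residue cis to the carbenoid vinyl group to give cis-divinylcyclopropane 7, which undergoes a [3,3] shift that forms C4–C5 and cleaves C8a–C7. The closest known reaction type is the tandem cyclopropanation/Cope rearrangement of vinyldiazoacetates with dienes (formal (4+3) cycloaddition). The seven-membered ring is closed by the C4–C5 σ-bond in a concerted, strain-driven sigmatropic enlargement of the three-membered ring through a boat transition state with both vinyl groups endo. Because both migrating termini are E, the isopropyl and silyloxy groups point outward on the same side of the boat and C4 and C5 emerge cis; their absolute configuration is transcribed from the catalyst-controlled face selectivity of the cyclopropanation, whose own two stereocentres then vanish as sp2 carbons. The step needs site selectivity (C7=C8 over C5=C6), cis-divinyl diastereoselectivity and carbenoid instead of vinylogous reactivity; these should be secured by the substitution pattern of 6, by the general preference of such carbenoids to place the π-substituent of the alkene cis to the vinyl donor, and by the isopropyl group on the vinylogous carbon together with a non-polar solvent.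

Step 5
Reactants: 8 ethyl (3S,4S)-4-[(tert-butyldimethylsilyl)oxy]-6-methyl-3-(propan-2-yl)cyclohepta-1,5-diene-1-carboxylate; 9 (2-methylprop-2-en-1-yl)magnesium chloride
Product: 11 ethyl (1S,2S,3S,4S)-4-[(tert-butyldimethylsilyl)oxy]-6-methyl-2-(2-methylprop-2-en-1-yl)-3-(propan-2-yl)cyclohept-5-ene-1-carboxylate, via silyl ketene acetal 10 (not isolated)
Conditions: CuBr·SMe2, TMSCl, THF, −78 °C; then NaOEt (cat.), EtOH, rt
Reagents that add atoms: chlorotrimethylsilane, C[Si](C)(C)Cl (its silyl group is carried only by intermediate 10)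
Why: Chlorosilane-accelerated 1,4-addition of an allylic copper reagent to the enoate should occur at C3a on the α face, opposite the adjacent C4 isopropyl and the C5 silyloxy group (both β), and ethoxide equilibration of the epimerisable C8a centre after ethanolysis of the silyl ketene acetal should place the ester trans to the new side chain (all-trans C8a/C3a/C4 array).

Step 6
Reactants: 11 ethyl (1S,2S,3S,4S)-4-[(tert-butyldimethylsilyl)oxy]-6-methyl-2-(2-methylprop-2-en-1-yl)-3-(propan-2-yl)cyclohept-5-ene-1-carboxylate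
Product: 12 (1S,2S,3S,4S)-4-[(tert-butyldimethylsilyl)oxy]-6-methyl-2-(2-methylprop-2-en-1-yl)-3-(propan-2-yl)cyclohept-5-ene-1-carbaldehyde
Conditions: DIBAL-H (1.1 equiv), CH2Cl2, −78 °C; Rochelle salt work-up
Reagents that add atoms: none
Why: Low-temperature DIBAL-H partial reduction stops at the aluminium hemiacetal, which releases the aldehyde (C1) on work-up; C8a already holds its thermodynamically preferred trans configuration.

Step 7
Reactants: 12 (1S,2S,3S,4S)-4-[(tert-butyldimethylsilyl)oxy]-6-methyl-2-(2-methylprop-2-en-1-yl)-3-(propan-2-yl)cyclohept-5-ene-1-carbaldehyde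
Product: 13 tert-butyl{[(1S,5R,6R,7S)-5-ethenyl-3-methyl-6-(2-methylprop-2-en-1-yl)-7-(propan-2-yl)cyclohept-2-en-1-yl]oxy}dimethylsilane
Conditions: Ph3PCH3Br, KOtBu, THF, 0 °C to rt
Reagents that add atoms: methylenetriphenylphosphorane, C=P(c1ccccc1)(c1ccccc1)c1ccccc1, made in the flask from methyltriphenylphosphonium bromide, C[P+](c1ccccc1)(c1ccccc1)c1ccccc1.[Br-]
Why: Wittig methylenation of the α-branched aldehyde with the non-stabilised ylide; any epimerisation at C8a can only return the favoured trans isomer.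

Step 8
Reactants: 13 tert-butyl{[(1S,5R,6R,7S)-5-ethenyl-3-methyl-6-(2-methylprop-2-en-1-yl)-7-(propan-2-yl)cyclohept-2-en-1-yl]oxy}dimethylsilane
Product: 14 tert-butyl{[(3aR,4S,5S,8aS)-2,7-dimethyl-4-(propan-2-yl)-3,3a,4,5,8,8a-hexahydroazulen-5-yl]oxy}dimethylsilane
Conditions: Grubbs II catalyst (5 mol%), CH2Cl2, 40 °C
Reagents that add atoms: none
Why: Ring-closing metathesis between the vinyl group (C1) and the 1,1-disubstituted methallyl olefin (C2) closes the trans-fused cyclopentene with loss of ethene and fixes the trisubstituted C1=C2 bond regiospecifically; the endocyclic trisubstituted C6=C7 olefin is inert.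

Step 9
Reactants: 14 tert-butyl{[(3aR,4S,5S,8aS)-2,7-dimethyl-4-(propan-2-yl)-3,3a,4,5,8,8a-hexahydroazulen-5-yl]oxy}dimethylsilane
Product: 15 (3aR,4S,5S,8aS)-2,7-dimethyl-4-(propan-2-yl)-3,3a,4,5,8,8a-hexahydroazulen-5-ol
Conditions: TBAF, THF, rt
Reagents that add atoms: none
Why: Fluoride-induced desilylation of the secondary silyl ether frees the C5 hydroxyl as the directing group for step 10.

Step 10
Reactants: 15 (3aR,4S,5S,8aS)-2,7-dimethyl-4-(propan-2-yl)-3,3a,4,5,8,8a-hexahydroazulen-5-ol
Product: 16 (3aR,4S,5S,6S,7R,8aS)-6,7-epoxy-2,7-dimethyl-4-(propan-2-yl)-3,3a,4,5,6,7,8,8a-octahydroazulen-5-ol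
Conditions: VO(acac)2 (5 mol%), t-BuOOH, CH2Cl2, 0 °C to rt
Reagents that add atoms: tert-butyl hydroperoxide, CC(C)(C)OO
Why: Vanadium-catalysed hydroxyl-directed epoxidation of the allylic alcohol should deliver oxygen to C6=C7 syn to the C5 hydroxyl (β face), as is general for cyclohept-2-enols, and should leave the remote C1=C2 olefin untouched.

Step 11
Reactants: 16 (3aR,4S,5S,6S,7R,8aS)-6,7-epoxy-2,7-dimethyl-4-(propan-2-yl)-3,3a,4,5,6,7,8,8a-octahydroazulen-5-ol
Product: 17 (3aR,4S,5R,7R,8aS)-2,7-dimethyl-4-(propan-2-yl)-3,3a,4,5,6,7,8,8a-octahydroazulene-5,7-diol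
Conditions: LiAlH4, THF, 0 °C to rt
Reagents that add atoms: none
Why: Hydride opening of the trisubstituted 2,3-epoxy alcohol by SN2 attack at the less substituted C6 leaves the C7–O bond intact and should give the tertiary β-carbinol of the syn-1,3-diol.

Step 12
Reactants: 17 (3aR,4S,5R,7R,8aS)-2,7-dimethyl-4-(propan-2-yl)-3,3a,4,5,6,7,8,8a-octahydroazulene-5,7-diol; 18 3-(benzyloxy)-4-methoxybenzoic acid
Product: 19 (3aR,4S,5R,7R,8aS)-7-hydroxy-2,7-dimethyl-4-(propan-2-yl)-3,3a,4,5,6,7,8,8a-octahydroazulen-5-yl 3-(benzyloxy)-4-methoxybenzoate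
Conditions: DCC, DMAP, CH2Cl2, rt
Reagents that add atoms: none
Why: Steglich esterification should acylate the secondary C5 hydroxyl with retention while the tertiary C7 hydroxyl stays free as the single directing group for step 13.

Step 13
Reactants: 19 (3aR,4S,5R,7R,8aS)-7-hydroxy-2,7-dimethyl-4-(propan-2-yl)-3,3a,4,5,6,7,8,8a-octahydroazulen-5-yl 3-(benzyloxy)-4-methoxybenzoate
Product: 20 (1S,2R,3aR,4S,5R,7R,8aS)-1,2-epoxy-7-hydroxy-2,7-dimethyl-4-(propan-2-yl)decahydroazulen-5-yl 3-(benzyloxy)-4-methoxybenzoate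
Conditions: VO(acac)2 (5 mol%), t-BuOOH, CH2Cl2, rt
Reagents that add atoms: tert-butyl hydroperoxide, CC(C)(C)OO
Why: Vanadium-catalysed epoxidation directed by the tertiary bishomoallylic C7 hydroxyl (β) should deliver oxygen to the β face of C1=C2, and the resulting syn epoxy alcohol cannot cyclise because backside attack on the epoxide from the β face is geometrically impossible.

Step 14
Reactants: 20 (1S,2R,3aR,4S,5R,7R,8aS)-1,2-epoxy-7-hydroxy-2,7-dimethyl-4-(propan-2-yl)decahydroazulen-5-yl 3-(benzyloxy)-4-methoxybenzoate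
Product: 21 (1S,2R,3aR,4S,5R,7R,8aS)-1,2-epoxy-7-hydroxy-2,7-dimethyl-4-(propan-2-yl)decahydroazulen-5-yl 3-hydroxy-4-methoxybenzoate (target)
Conditions: H2 (1 atm), 10% Pd/C, EtOAc, rt
Reagents that add atoms: none
Why: Hydrogenolysis of the aryl benzyl ether over palladium in a neutral solvent should not touch the trialkyl epoxide, the ester or the tertiary alcohol.

**Compound list**

1 | 3-methylbutanal | CC(C)CC=O | starting material
2 | ethyl diazoacetate | CCOC(=O)C=[N+]=[N-] | starting material
3 | ethyl 2-diazo-3-hydroxy-5-methylhexanoate (racemic) | CCOC(=O)C(=[N+]=[N-])C(O)CC(C)C | intermediate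
4 | ethyl (E)-2-diazo-5-methylhex-3-enoate | CCOC(=O)C(=[N+]=[N-])/C=C/C(C)C | intermediate
5 | 3-methylbut-2-enal | CC(C)=CC=O | starting material
6 | (E)-tert-butyldimethyl[(3-methylbuta-1,3-dien-1-yl)oxy]silane | CC(=C)/C=C/O[Si](C)(C)C(C)(C)C | intermediate
7 | ethyl (1R,2R)-2-[(E)-2-{[tert-butyl(dimethyl)silyl]oxy}ethenyl]-2-methyl-1-[(E)-3-methylbut-1-en-1-yl]cyclopropane-1-carboxylate | CCOC(=O)[C@@]1(/C=C/C(C)C)C[C@]1(C)/C=C/O[Si](C)(C)C(C)(C)C | intermediate (not isolated)
8 | ethyl (3S,4S)-4-[(tert-butyldimethylsilyl)oxy]-6-methyl-3-(propan-2-yl)cyclohepta-1,5-diene-1-carboxylate | CCOC(=O)C1=C[C@H](C(C)C)[C@H](O[Si](C)(C)C(C)(C)C)C=C(C)C1 | intermediate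
9 | (2-methylprop-2-en-1-yl)magnesium chloride | CC(=C)C[Mg]Cl | starting material
10 | tert-butyl{[(1S,6S,7S)-5-[ethoxy(trimethylsilyloxy)methylidene]-3-methyl-6-(2-methylprop-2-en-1-yl)-7-(propan-2-yl)cyclohept-2-en-1-yl]oxy}dimethylsilane | CC(C)(C)[Si](C)(C)O[C@@H]1C=C(C)CC(=C(OCC)O[Si](C)(C)C)[C@@H](CC(C)=C)[C@@H]1C(C)C | intermediate (not isolated)
11 | ethyl (1S,2S,3S,4S)-4-[(tert-butyldimethylsilyl)oxy]-6-methyl-2-(2-methylprop-2-en-1-yl)-3-(propan-2-yl)cyclohept-5-ene-1-carboxylate | CC(C)(C)[Si](C)(C)O[C@@H]1C=C(C)C[C@H](C(=O)OCC)[C@@H](CC(C)=C)[C@@H]1C(C)C | intermediate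
12 | (1S,2S,3S,4S)-4-[(tert-butyldimethylsilyl)oxy]-6-methyl-2-(2-methylprop-2-en-1-yl)-3-(propan-2-yl)cyclohept-5-ene-1-carbaldehyde | CC(C)(C)[Si](C)(C)O[C@@H]1C=C(C)C[C@H](C=O)[C@@H](CC(C)=C)[C@@H]1C(C)C | intermediate
13 | tert-butyl{[(1S,5R,6R,7S)-5-ethenyl-3-methyl-6-(2-methylprop-2-en-1-yl)-7-(propan-2-yl)cyclohept-2-en-1-yl]oxy}dimethylsilane | CC(C)(C)[Si](C)(C)O[C@@H]1C=C(C)C[C@H](C=C)[C@@H](CC(C)=C)[C@@H]1C(C)C | intermediate
14 | tert-butyl{[(3aR,4S,5S,8aS)-2,7-dimethyl-4-(propan-2-yl)-3,3a,4,5,8,8a-hexahydroazulen-5-yl]oxy}dimethylsilane | CC(C)(C)[Si](C)(C)O[C@@H]1C=C(C)C[C@H]2[C@@H](CC(C)=C2)[C@@H]1C(C)C | intermediate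
15 | (3aR,4S,5S,8aS)-2,7-dimethyl-4-(propan-2-yl)-3,3a,4,5,8,8a-hexahydroazulen-5-ol | O[C@@H]1C=C(C)C[C@H]2[C@@H](CC(C)=C2)[C@@H]1C(C)C | intermediate
16 | (3aR,4S,5S,6S,7R,8aS)-6,7-epoxy-2,7-dimethyl-4-(propan-2-yl)-3,3a,4,5,6,7,8,8a-octahydroazulen-5-ol | O[C@@H]1[C@@H]2O[C@]2(C)C[C@H]3[C@@H](CC(C)=C3)[C@@H]1C(C)C | intermediate
17 | (3aR,4S,5R,7R,8aS)-2,7-dimethyl-4-(propan-2-yl)-3,3a,4,5,6,7,8,8a-octahydroazulene-5,7-diol | O[C@@H]1C[C@](C)(O)C[C@H]2[C@@H](CC(C)=C2)[C@@H]1C(C)C | intermediate
18 | 3-(benzyloxy)-4-methoxybenzoic acid | COc1ccc(C(=O)O)cc1OCc1ccccc1 | starting material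
19 | (3aR,4S,5R,7R,8aS)-7-hydroxy-2,7-dimethyl-4-(propan-2-yl)-3,3a,4,5,6,7,8,8a-octahydroazulen-5-yl 3-(benzyloxy)-4-methoxybenzoate | COc1ccc(C(=O)O[C@@H]2C[C@](C)(O)C[C@H]3[C@@H](CC(C)=C3)[C@@H]2C(C)C)cc1OCc1ccccc1 | intermediate
20 | (1S,2R,3aR,4S,5R,7R,8aS)-1,2-epoxy-7-hydroxy-2,7-dimethyl-4-(propan-2-yl)decahydroazulen-5-yl 3-(benzyloxy)-4-methoxybenzoate | COc1ccc(C(=O)O[C@@H]2C[C@](C)(O)C[C@H]3[C@@H](C[C@@]4(C)O[C@@H]34)[C@@H]2C(C)C)cc1OCc1ccccc1 | intermediate
21 | (1S,2R,3aR,4S,5R,7R,8aS)-1,2-epoxy-7-hydroxy-2,7-dimethyl-4-(propan-2-yl)decahydroazulen-5-yl 3-hydroxy-4-methoxybenzoate | COc1ccc(C(=O)O[C@@H]2C[C@](C)(O)C[C@H]3[C@@H](C[C@@]4(C)O[C@@H]34)[C@@H]2C(C)C)cc1O | target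

**Summary**

Total step count: 14.
Longest linear sequence: 13 steps (steps 1, 2 and 4–14; step 3 is a one-step branch).

Steps most likely to fail:

1. Step 4. The electrophilic carbenoid may be captured at the silyl enol ether end of 6 (cyclopropanation of C5=C6 or stepwise zwitterionic capture leading to (3+2) products). Alternatively the trans-divinylcyclopropane may form and rearrange only on heating, with loss of enantiopurity. The fallback sets out from 4 and returns at 8; it takes the donor oxygen out of the diene and makes the C5–O bond after ring formation. Zirconium-catalysed hydroboration of commercial 2-methylbut-1-en-3-yne with pinacolborane gives (E)-4,4,5,5-tetramethyl-2-(3-methylbuta-1,3-dien-1-yl)-1,3,2-dioxaborolane F1, in which the 1,1-disubstituted olefin is the only nucleophilic site. The same Rh2(R-DOSP)4 cyclopropanation/Cope sequence with 4 should then give ethyl (3S,4S)-6-methyl-3-(propan-2-yl)-4-(4,4,5,5-tetramethyl-1,3,2-dioxaborolan-2-yl)cyclohepta-1,5-diene-1-carboxylate F2. Stereoretentive oxidation of the C–B bond (NaBO3·4H2O, THF/H2O) gives ethyl (3S,4S)-4-hydroxy-6-methyl-3-(propan-2-yl)cyclohepta-1,5-diene-1-carboxylate F3, and silylation (TBSCl, imidazole, DMF) returns 8.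

2. Step 5. The allylic organometallic may add 1,2 to the ester, or may fail to reach the hindered β-carbon C3a. The fallback sets out from 8 and returns at 11; it makes the C3a–C3 bond by a radical instead of a polar process. Conjugate addition of benzeneselenol (PhSeSePh, NaBH4, AcOH, EtOH) to 8 gives ethyl (3R,4R)-4-[(tert-butyldimethylsilyl)oxy]-6-methyl-2-(phenylselanyl)-3-(propan-2-yl)cyclohept-5-ene-1-carboxylate F4 as a mixture at C1/C2 of the cycloheptene. Keck radical allylation with tributyl(2-methylallyl)stannane (AIBN, benzene, 80 °C) should attach the methallyl group to the C3a radical anti to the C4 isopropyl group, and NaOEt/EtOH equilibration at C8a then gives 11.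

3. Step 13. Delivery by the tertiary C7 hydroxyl may be poor, so that oxygen is transferred unselectively or to the α face of C1=C2. The fallback sets out from 19 and returns at 20; it replaces substrate direction by reagent control. Shi epoxidation is used with the enantiomer of the fructose-derived ketone whose spiro transition state matches the β face (Oxone, K2CO3, MeCN/dimethoxymethane/H2O, 0 °C). This fallback makes no compound outside the list: none F0.

Further compounds
F1 | step 4 | (E)-4,4,5,5-tetramethyl-2-(3-methylbuta-1,3-dien-1-yl)-1,3,2-dioxaborolane | CC(=C)/C=C/B1OC(C)(C)C(C)(C)O1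
F2 | step 4 | ethyl (3S,4S)-6-methyl-3-(propan-2-yl)-4-(4,4,5,5-tetramethyl-1,3,2-dioxaborolan-2-yl)cyclohepta-1,5-diene-1-carboxylate | CCOC(=O)C1=C[C@H](C(C)C)[C@H](B2OC(C)(C)C(C)(C)O2)C=C(C)C1
F3 | step 4 | ethyl (3S,4S)-4-hydroxy-6-methyl-3-(propan-2-yl)cyclohepta-1,5-diene-1-carboxylate | CCOC(=O)C1=C[C@H](C(C)C)[C@H](O)C=C(C)C1
F4 | step 5 | ethyl (3R,4R)-4-[(tert-butyldimethylsilyl)oxy]-6-methyl-2-(phenylselanyl)-3-(propan-2-yl)cyclohept-5-ene-1-carboxylate | CC(C)(C)[Si](C)(C)O[C@@H]1C=C(C)CC(C(=O)OCC)C([Se]c2ccccc2)[C@@H]1C(C)C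
F0 | step 13 | none | none
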